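**Retrosynthetic overview**

- Benzofuran numbering is used (O1, C2, C3, C3a–C7a). Ring A is the benzene ring and is bought. Ring B, the dihydrofuran, is the only ring to be formed, and it is formed last.
- The last disconnection is C3a–C3 of ring B together with the C3 acetate. This leads to the open iodo aldehyde 12, which closes by a catalytic asymmetric Ni/Cr (Nozaki–Hiyama–Kishi) reaction with acetyl trapping in the same flask.
- The enabling feature is that C3 is a benzylic carbinol carbon bonded to C3a, the ring A carbon ortho to O1. With C3 as CHO and iodine on C3a, the O1–C2 tether holds both ends in a five-atom array. The CHO group is also the only group in the molecule that an aryl chromium attacks.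
- C2(O1)–C(=CH2)CO2Me is a Morita–Baylis–Hillman retron. O1–C2 comes from a palladium-catalysed asymmetric allylic etherification of the racemic carbonate 4 with iodophenol 5, which sets C2.
- The side chain is built by asymmetric transfer hydrogenation of the aryl ketone (sets the carbinol centre) followed by angeloylation without isomerisation. Both are done before ring closure, so the labile cis 3-acetate is made last.

Key step: step 8

Assumption: the sense of induction of the (R,R)-bisphosphine in step 3 and of the (S)-sulfonamide ligand in step 8 is taken by analogy with related substrates. If the opposite sense is found, the enantiomeric ligand is used and nothing else changes. Compounds 1, 2, 5 and 8 are commercial.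

Step 1
Reactants: 1 (tert-butyldimethylsilyloxy)acetaldehyde; 2 methyl acrylate
Product: 3 methyl 4-[(tert-butyldimethylsilyl)oxy]-3-hydroxy-2-methylidenebutanoate (racemic)
Conditions: DABCO (0.5 equiv), 2 (3 equiv), 1,4-dioxane/H2O, rt
Reagents that add atoms: none
Why: Morita–Baylis–Hillman reaction, in which DABCO adds to 2, the ammonium enolate attacks the reactive α-silyloxy aldehyde 1 and the amine is expelled, giving the C2(OH)–C(=CH2)CO2Me unit as a racemate, which is of no concern because step 3 resets this centre.

Step 2
Reactants: 3 racemic allylic alcohol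
Product: 4 methyl 4-[(tert-butyldimethylsilyl)oxy]-3-[(methoxycarbonyl)oxy]-2-methylidenebutanoate (racemic)
Conditions: ClCO2Me, pyridine, CH2Cl2, 0 °C
Reagents that add atoms: methyl chloroformate, COC(=O)Cl
Why: Standard O-acylation of a secondary allylic alcohol with a chloroformate, run with pyridine alone so that no strongly nucleophilic amine triggers allylic transposition, and it installs the leaving group for step 3.

Step 3
Reactants: 4 racemic carbonate; 5 1-(4-hydroxy-3-iodophenyl)ethanone
Product: 6 methyl (3S)-3-(4-acetyl-2-iodophenoxy)-4-[(tert-butyldimethylsilyl)oxy]-2-methylidenebutanoate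
Conditions: Pd2(dba)3·CHCl3 (2 mol %), N,N'-[(1R,2R)-cyclohexane-1,2-diyl]bis[2-(diphenylphosphanyl)benzamide] (6 mol %), CH2Cl2, rt
Reagents that add atoms: none
Why: Palladium-catalysed asymmetric allylic etherification run as a dynamic kinetic asymmetric transformation of a Morita–Baylis–Hillman carbonate, in which both enantiomers of 4 ionise to π-allyl complexes that interconvert through the unsubstituted CH2 terminus, the released methoxide deprotonates 5, and the chiral pocket steers the phenoxide to the substituted terminus of one complex, which sets C2 as S, while ionisation at room temperature outruns insertion of zerovalent palladium into the C–I bond.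

Step 4
Reactants: 6 aryl methyl ketone
Product: 7 methyl (3S)-4-[(tert-butyldimethylsilyl)oxy]-3-{4-[(1S)-1-hydroxyethyl]-2-iodophenoxy}-2-methylidenebutanoate
Conditions: RuCl[(S,S)-TsDPEN](p-cymene) (1 mol %), HCO2H/Et3N 5:2, EtOAc, rt
Reagents that add atoms: none
Why: Asymmetric transfer hydrogenation of an aryl methyl ketone, in which the ruthenium hydride of the (S,S)-TsDPEN complex delivers hydride to the Re face of the C=O group through the six-membered outer-sphere transition state, setting the carbinol centre as S without touching the acrylate, the aryl iodide or C2.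

Step 5
Reactants: 7 (S)-benzylic alcohol; 8 angelic acid [(Z)-2-methylbut-2-enoic acid]
Product: 10 (1S)-1-(4-{[(2S)-1-[(tert-butyldimethylsilyl)oxy]-3-(methoxycarbonyl)but-3-en-2-yl]oxy}-3-iodophenyl)ethyl (Z)-2-methylbut-2-enoate, via angelic 2,4,6-trichlorobenzoic anhydride 9 (not isolated)
Conditions: 8, 2,4,6-trichlorobenzoyl chloride, Et3N, toluene, rt; then 7, toluene, 75 °C (no DMAP)
Reagents that add atoms: none
Why: Yamaguchi-type mixed-anhydride esterification without nucleophilic catalyst, in which the alcohol attacks the unhindered angeloyl carbonyl of 9, the carbinol C–O bond is not broken so the S centre is retained, and the absence of DMAP closes the addition–elimination path by which angelates turn into tiglates.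

Step 6
Reactants: 10 silyl ether
Product: 11 (1S)-1-(4-{[(2S)-1-hydroxy-3-(methoxycarbonyl)but-3-en-2-yl]oxy}-3-iodophenyl)ethyl (Z)-2-methylbut-2-enoate
Conditions: HF·pyridine, pyridine, THF, 0 °C
Reagents that add atoms: none
Why: Fluoride-driven cleavage of a primary silyl ether in a pyridine-buffered, non-basic medium, which spares the benzylic angelate and forms no alkoxide that could lactonise onto the methyl ester or displace the allylic aryloxide, provided 11 is taken on at once.

Step 7
Reactants: 11 primary alcohol
Product: 12 methyl (3S)-3-{2-iodo-4-[(1S)-1-{[(Z)-2-methylbut-2-enoyl]oxy}ethyl]phenoxy}-2-methylidene-4-oxobutanoate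
Conditions: Dess–Martin periodinane, NaHCO3, CH2Cl2, 0 °C; short pad filtration, used the same day
Reagents that add atoms: none
Why: Dess–Martin oxidation, a base-free oxidation of primary alcohols that stops at the aldehyde, so the doubly activated C2–H of 12 is not removed and both the S centre and the position of the alkene should hold, as they do in other 2-alkoxybut-3-enals handled in this way.

Step 8
Reactants: 12 iodo aldehyde
Product: 14 methyl 2-[(2S,3S)-3-acetoxy-5-{(1S)-1-[(Z)-2-methylbut-2-enoyloxy]ethyl}-2,3-dihydrobenzofuran-2-yl]acrylate (CNP0168827.1), via zirconium alkoxide 13 (not isolated)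
Conditions: CrCl2 (10 mol %), (S)-N-[2-(4-isopropyl-4,5-dihydro-1,3-oxazol-2-yl)-6-methylphenyl]methanesulfonamide (11 mol %), 1,8-bis(dimethylamino)naphthalene (11 mol %, used to preform the chromium complex), NiCl2·(2,9-dimethyl-1,10-phenanthroline) (1 mol %), Mn (2 equiv), Cp2ZrCl2 (1.1 equiv), LiCl (2 equiv), MeCN (0.02 M), rt; then Ac2O, pyridine, 0 °C, same flask
Reagents that add atoms: acetic anhydride, CC(=O)OC(C)=O
Why: Zerovalent nickel, formed from the NiCl2 complex by Mn, inserts into the C3a–I bond, the aryl group passes to trivalent chromium held by the chiral sulfonamide–oxazoline ligand, this σ-aryl chromium adds to the C3 aldehyde, and Cp2ZrCl2 takes over the alkoxide (13) so that Mn can return chromium to the divalent state. The closest known reaction type is the catalytic asymmetric Nozaki–Hiyama–Kishi (Ni/Cr) coupling and its intramolecular form used for ring closure of iodo aldehydes. Ring B closes in the 5-exo-trig mode, because the carbon–metal σ orbital at C3a lies in the plane of ring A and the two-atom O1–C2 tether places the C3 carbonyl carbon within its reach. The new stereocentre C3 is set by the ligand on chromium, which should expose the Si face of the aldehyde (3S, oxygen cis to the acrylate on C2), and C2 is kept because the medium holds no free base. The step needs attack on the aldehyde in the presence of the acrylate, the angelate and the methyl ester, which the aldehyde selectivity of organochromium reagents secures, while a phenanthroline-saturated nickel at low loading keeps short the lifetime of the aryl nickel that could insert 5-exo into the acrylate. Acetic anhydride added to the same flask acylates 13 before the cis alkoxide can attack the neighbouring methyl ester, so ring B, C3 and the acetate arrive in one operation.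

**Compound list**

1 | (tert-butyldimethylsilyloxy)acetaldehyde | O=CCO[Si](C)(C)C(C)(C)C | starting material
2 | methyl acrylate | C=CC(=O)OC | starting material
3 | methyl 4-[(tert-butyldimethylsilyl)oxy]-3-hydroxy-2-methylidenebutanoate (racemic) | C=C(C(=O)OC)C(O)CO[Si](C)(C)C(C)(C)C | intermediate
4 | methyl 4-[(tert-butyldimethylsilyl)oxy]-3-[(methoxycarbonyl)oxy]-2-methylidenebutanoate (racemic) | C=C(C(=O)OC)C(OC(=O)OC)CO[Si](C)(C)C(C)(C)C | intermediate
5 | 1-(4-hydroxy-3-iodophenyl)ethanone | CC(=O)c1ccc(O)c(I)c1 | starting material
6 | methyl (3S)-3-(4-acetyl-2-iodophenoxy)-4-[(tert-butyldimethylsilyl)oxy]-2-methylidenebutanoate | C=C(C(=O)OC)[C@@H](CO[Si](C)(C)C(C)(C)C)Oc1ccc(C(C)=O)cc1I | intermediate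
7 | methyl (3S)-4-[(tert-butyldimethylsilyl)oxy]-3-{4-[(1S)-1-hydroxyethyl]-2-iodophenoxy}-2-methylidenebutanoate | C=C(C(=O)OC)[C@@H](CO[Si](C)(C)C(C)(C)C)Oc1ccc([C@H](C)O)cc1I | intermediate
8 | angelic acid, (Z)-2-methylbut-2-enoic acid | C/C=C(/C)C(=O)O | starting material
9 | angelic 2,4,6-trichlorobenzoic anhydride (not isolated) | C/C=C(/C)C(=O)OC(=O)c1c(Cl)cc(Cl)cc1Cl | intermediate
10 | (1S)-1-(4-{[(2S)-1-[(tert-butyldimethylsilyl)oxy]-3-(methoxycarbonyl)but-3-en-2-yl]oxy}-3-iodophenyl)ethyl (Z)-2-methylbut-2-enoate | C=C(C(=O)OC)[C@@H](CO[Si](C)(C)C(C)(C)C)Oc1ccc([C@H](C)OC(=O)/C(C)=C\C)cc1I | intermediate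
11 | (1S)-1-(4-{[(2S)-1-hydroxy-3-(methoxycarbonyl)but-3-en-2-yl]oxy}-3-iodophenyl)ethyl (Z)-2-methylbut-2-enoate | C=C(C(=O)OC)[C@@H](CO)Oc1ccc([C@H](C)OC(=O)/C(C)=C\C)cc1I | intermediate
12 | methyl (3S)-3-{2-iodo-4-[(1S)-1-{[(Z)-2-methylbut-2-enoyl]oxy}ethyl]phenoxy}-2-methylidene-4-oxobutanoate | C=C(C(=O)OC)[C@@H](C=O)Oc1ccc([C@H](C)OC(=O)/C(C)=C\C)cc1I | intermediate
13 | chlorobis(cyclopentadienyl)zirconium (2S,3S)-3-alkoxide of the closed ring B (not isolated; cyclopentadienyl rings drawn σ-bonded) | C=C(C(=O)OC)[C@@H]1Oc2ccc([C@H](C)OC(=O)/C(C)=C\C)cc2[C@@H]1O[Zr](Cl)(C1C=CC=C1)C1C=CC=C1 | intermediate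
14 | methyl 2-[(2S,3S)-3-acetoxy-5-{(1S)-1-[(Z)-2-methylbut-2-enoyloxy]ethyl}-2,3-dihydrobenzofuran-2-yl]acrylate (CNP0168827.1) | C=C(C(=O)OC)[C@@H]1Oc2ccc([C@H](C)OC(=O)/C(C)=C\C)cc2[C@@H]1OC(C)=O | target

Total step count: 8
Longest linear sequence: 8 steps (1 or 2 to 14)

**Steps most likely to fail**

Step 8. Three things may go wrong.
- The cis alkoxide may attack the neighbouring methyl ester (lactonisation) before it is acetylated.
- Facial selectivity may be poor if the ligand is mismatched with C2.
- Aldehyde 12 may enolise in the Lewis acidic medium.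

The fallback sets out from 12 and comes back at 14.
- The same Ni/Cr closure is run with the enantiomeric (R)-sulfonamide ligand, so that the aryl group adds to the Re face.
- Aqueous work-up should give the trans alcohol methyl 2-[(2S,3R)-3-hydroxy-5-{(1S)-1-[(Z)-2-methylbut-2-enoyloxy]ethyl}-2,3-dihydrobenzofuran-2-yl]acrylate F1. Its hydroxyl group cannot reach the ester, so it can be purified.
- The acetate is then brought in with inversion by a Mitsunobu reaction (AcOH, PPh3, DIAD, toluene, −20 °C) to give 14.

The oxygen-bearing configuration at C3 is thus fixed by SN2 displacement and not by direct catalyst control, and a free cis alkoxide never exists.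

Step 3. The rather good aryloxide leaving group may be re-ionised by zerovalent palladium, with leakage to the linear allyl ether and erosion of enantiopurity. Insertion into the C–I bond is a second risk.

The fallback sets out from 3 and comes back at 6. It uses metal-free Lewis-base catalysis in place of π-allyl palladium chemistry.
- Alcohol 3 is converted (Boc2O, DMAP cat., CH2Cl2) into methyl 3-[(tert-butoxycarbonyl)oxy]-4-[(tert-butyldimethylsilyl)oxy]-2-methylidenebutanoate F2.
- A cinchona-derived tertiary amine, (DHQD)2PHAL or its pseudo-enantiomer, chosen for the S ether, effects an SN2'–SN2' substitution with 5 in toluene.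
- The amine adds to the CH2 terminus and expels the carbonate, the tert-butoxide formed deprotonates 5, and the phenoxide attacks the secondary carbon of the chiral allyl ammonium ion. Only the branched ether 6 can form by this mechanism.

Step 5. The angeloyl group may isomerise from Z to E while its carbonyl is activated, or acylation may be too slow at a tolerable temperature.

The fallback sets out from 6 and comes back at 10.
- Ketone 6 is reduced with the enantiomeric catalyst RuCl[(R,R)-TsDPEN](p-cymene) to methyl (3S)-4-[(tert-butyldimethylsilyl)oxy]-3-{4-[(1R)-1-hydroxyethyl]-2-iodophenoxy}-2-methylidenebutanoate F3.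
- Angelic acid 8 then serves as the nucleophile in a Mitsunobu reaction (PPh3, DIAD, toluene, −20 to 0 °C). Inversion should give the S ester 10.
- The acid is never activated at its carbonyl group, so the alkene geometry cannot be lost.

**Further compounds**

F1 | step 8 | methyl 2-[(2S,3R)-3-hydroxy-5-{(1S)-1-[(Z)-2-methylbut-2-enoyloxy]ethyl}-2,3-dihydrobenzofuran-2-yl]acrylate | C=C(C(=O)OC)[C@@H]1Oc2ccc([C@H](C)OC(=O)/C(C)=C\C)cc2[C@H]1O
F2 | step 3 | methyl 3-[(tert-butoxycarbonyl)oxy]-4-[(tert-butyldimethylsilyl)oxy]-2-methylidenebutanoate (racemic) | C=C(C(=O)OC)C(OC(=O)OC(C)(C)C)CO[Si](C)(C)C(C)(C)C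
F3 | step 5 | methyl (3S)-4-[(tert-butyldimethylsilyl)oxy]-3-{4-[(1R)-1-hydroxyethyl]-2-iodophenoxy}-2-methylidenebutanoate | C=C(C(=O)OC)[C@@H](CO[Si](C)(C)C(C)(C)C)Oc1ccc([C@@H](C)O)cc1I
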